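Ring D, the trans-3-methyloxolan-2-one on the ethyl-bearing side chain, is cut at its C4–C5 bond (CH2–CH–O). The key step exploits the C5–O1–C2 linkage of this ring: it is pre-formed as an ester whose acyl carbon is C5 and whose alkoxy carbon is the future C2, while C4 carries iodine. SmI2 inverts the polarity of C4, which closes the five-membered ring onto C5 in one operation (O-to-C acyl shift). This joins two electrophilic carbons and leaves a ketone for a relay reduction from the neighbouring stereocentre. The precursor is the (R)-3-iodo-2-methylpropyl ester of a bicyclic lactam acid; rings A and B come from pyroglutaminol.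

Key step: step 7

Remark: rings are A (azepane), B (pyrrolidine), C (lactone on ring B) and D (lactone on the side chain), ring D being numbered as an oxolan-2-one (O1, C2 carbonyl, C3 methyl-bearing, C4 methylene, C5 carbinol); 1, 2, 5, 11 and 20 are taken as purchasable.

Step 1
Reactants: 1 (S)-5-(hydroxymethyl)pyrrolidin-2-one; 2 ethyl 2-(triphenyl-λ5-phosphanylidene)butanoate
Product: 4 ethyl (2E)-2-ethyl-3-[(2S)-5-oxopyrrolidin-2-yl]prop-2-enoate, via aldehyde 3 (not isolated)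
Conditions: PhI(OAc)2, TEMPO (cat.), CH2Cl2/MeCN, rt; then 2, 40 °C
Reagents that add atoms: none
Why: One-pot TEMPO oxidation and Wittig olefination with the stabilized ylide traps the epimerizable aldehyde at once and should give the E enoate (ester trans to the ring carbon), with the ring stereocentre taken unchanged from the chiral pool.

Step 2
Reactants: 4 ethyl (2E)-2-ethyl-3-[(2S)-5-oxopyrrolidin-2-yl]prop-2-enoate; 5 1-bromo-4-chlorobutane
Product: 8 ethyl (2S,3R)-7-chloro-2-ethyl-3-[(2S)-5-oxopyrrolidin-2-yl]heptanoate, via Grignard reagent 6 (not isolated), via silyl ketene acetal 7 (not isolated)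
Conditions: Mg, THF (5 to 6); 6 (3.5 equiv), CuBr·SMe2 (0.2 equiv), Me3SiCl, DMPU, THF, −78 to −40 °C; then AcOH, −78 °C; aq. NH4Cl
Reagents that add atoms: none
Why: In this copper-catalysed, Me3SiCl-accelerated 1,4-addition of a Grignard reagent the lactam N–H is silylated in situ, allylic 1,3-strain with the cis ethyl group holds the ring C–H in the alkene plane, the alkyl group should enter anti to the silylated ring nitrogen (Felkin–Anh type, C3 of the heptanoate R), and cold protonation of 7 anti to the pyrrolidinone, the larger allylic substituent, should set C2 as S.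

Step 3
Reactants: 8 ethyl (2S,3R)-7-chloro-2-ethyl-3-[(2S)-5-oxopyrrolidin-2-yl]heptanoate
Product: 9 ethyl (2S)-2-[(9R,9aS)-3-oxooctahydro-1H-pyrrolo[1,2-a]azepin-9-yl]butanoate
Conditions: NaH (1.1 equiv), NaI (cat.), DMF, high dilution, 0 to 50 °C
Reagents that add atoms: none
Why: Intramolecular N-alkylation (7-exo-tet) of the lactam sodium salt by the primary chloride closes ring A, and because the N–H is far more acidic than the ester α-C–H the side-chain stereocentre is not touched.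

Step 4
Reactants: 9 ethyl (2S)-2-[(9R,9aS)-3-oxooctahydro-1H-pyrrolo[1,2-a]azepin-9-yl]butanoate
Product: 10 (2S)-2-[(9R,9aS)-3-oxooctahydro-1H-pyrrolo[1,2-a]azepin-9-yl]butanoic acid
Conditions: LiOH, THF/MeOH/H2O, 40 °C; then 1 M HCl
Reagents that add atoms: lithium hydroxide, [Li+].[OH-]
Why: Saponification of the ethyl ester should proceed without enolization of the α-branched ester, and the tertiary lactam is inert to hydroxide at this temperature.

Step 5
Reactants: 11 (R)-3-bromo-2-methylpropan-1-ol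
Product: 12 (R)-3-iodo-2-methylpropan-1-ol
Conditions: NaI, acetone, reflux
Reagents that add atoms: sodium iodide, [Na+].[I-]
Why: Finkelstein halide exchange is an SN2 reaction at the primary carbon, so the stereocentre is not involved.

Step 6
Reactants: 10 (2S)-2-[(9R,9aS)-3-oxooctahydro-1H-pyrrolo[1,2-a]azepin-9-yl]butanoic acid; 12 (R)-3-iodo-2-methylpropan-1-ol
Product: 13 (2R)-3-iodo-2-methylpropyl (2S)-2-[(9R,9aS)-3-oxooctahydro-1H-pyrrolo[1,2-a]azepin-9-yl]butanoate
Conditions: EDC, DMAP (cat.), CH2Cl2, 0 °C to rt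
Reagents that add atoms: none
Why: Steglich esterification of the primary alcohol under mild carbodiimide activation should keep the α-stereocentre of the acid and puts the C5–O–C2 tether of ring D in place.

Step 7
Reactants: 13 (2R)-3-iodo-2-methylpropyl (2S)-2-[(9R,9aS)-3-oxooctahydro-1H-pyrrolo[1,2-a]azepin-9-yl]butanoate
Product: 15 (9R,9aS)-9-[(3S,6S)-7-hydroxy-6-methyl-4-oxoheptan-3-yl]octahydro-3H-pyrrolo[1,2-a]azepin-3-one, via samarium hemiketalate 14 (not isolated)
Conditions: SmI2 (2.5 equiv), Fe(dbm)3 (iron tris(dibenzoylmethanate), 2 mol%), THF, −30 °C to rt; then aq. NH4Cl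
Reagents that add atoms: none
Why: SmI2 reduces the primary C–I bond in two one-electron steps to an alkylsamarium, so C4 of ring D, an electrophile in 13, becomes a nucleophile and attacks the ester carbonyl carbon (C5 of ring D), also an electrophile; the closest known reaction type is the samarium-Barbier intramolecular nucleophilic acyl substitution of iodoalkyl esters (1,4 O-to-C acyl shift). The ring that closes is the five-membered 2-oxidooxolane of 14 (C5, C4, C3, the future C2 and the ester oxygen), by 5-exo-trig attack on the C=O. The tetrahedral samarium hemiketalate persists in the flask, which stops a second addition and keeps the ketone from being reduced, and it opens on aqueous work-up to the γ-hydroxy ketone 15. No stereocentre is created: C3 of ring D is bought with 12 and the hemiketal carbon becomes the ketone. The step needs chemoselectivity for C–I over the lactam and ester carbonyls, which SmI2 without HMPA or water provides, and it must not epimerize the ethyl-bearing carbon next to the new ketone, which the cold, non-basic medium and the persistent hemiketalate secure. The ketone so unveiled is what allows the next step to set C5 by Felkin–Anh relay from that neighbouring centre.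

Step 8
Reactants: 15 (9R,9aS)-9-[(3S,6S)-7-hydroxy-6-methyl-4-oxoheptan-3-yl]octahydro-3H-pyrrolo[1,2-a]azepin-3-one
Product: 16 (9R,9aS)-9-[(3S,4R,6S)-4,7-dihydroxy-6-methylheptan-3-yl]octahydro-3H-pyrrolo[1,2-a]azepin-3-one
Conditions: LiBH(s-Bu)3 (L-Selectride, 2.5 equiv), THF, −78 °C; then aq. NaOH
Reagents that add atoms: none
Why: Felkin–Anh-controlled ketone reduction by the bulky hydride, anti to the ring carbon on the adjacent ethyl-bearing stereocentre, should set the carbinol carbon (C5 of ring D) as R, and the tertiary lactam is not reduced at −78 °C.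

Step 9
Reactants: 16 (9R,9aS)-9-[(3S,4R,6S)-4,7-dihydroxy-6-methylheptan-3-yl]octahydro-3H-pyrrolo[1,2-a]azepin-3-one
Product: 19 (9R,9aS)-9-{(1S)-1-[(2R,4S)-4-methyl-5-oxooxolan-2-yl]propyl}octahydro-3H-pyrrolo[1,2-a]azepin-3-one, via hydroxy aldehyde 17 (not isolated), via lactol 18 (not isolated)
Conditions: PhI(OAc)2 (2.5 equiv), TEMPO (cat.), CH2Cl2, rt
Reagents that add atoms: none
Why: In this oxidative lactonization of a 1,4-diol TEMPO oxidizes the primary alcohol selectively, the secondary hydroxyl traps the aldehyde as the lactol and this is oxidized on to the γ-lactone, which completes ring D without touching a stereocentre.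

Step 10
Reactants: 20 3-methylfuran-2(5H)-one
Product: 21 triisopropyl[(3-methylfuran-2-yl)oxy]silane
Conditions: i-Pr3SiOTf, Et3N, CH2Cl2, 0 °C
Reagents that add atoms: triisopropylsilyl trifluoromethanesulfonate, CC(C)[Si](OS(=O)(=O)C(F)(F)F)(C(C)C)C(C)C
Why: Soft enolization and O-silylation of the butenolide gives the aromatic 2-silyloxyfuran (silyl dienol ether formation).

Step 11
Reactants: 19 (9R,9aS)-9-{(1S)-1-[(2R,4S)-4-methyl-5-oxooxolan-2-yl]propyl}octahydro-3H-pyrrolo[1,2-a]azepin-3-one; 21 triisopropyl[(3-methylfuran-2-yl)oxy]silane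
Product: 24 (5S)-3-methyl-5-[(3S,9R,9aS)-9-{(1S)-1-[(2R,4S)-4-methyl-5-oxooxolan-2-yl]propyl}octahydro-1H-pyrrolo[1,2-a]azepin-3-yl]furan-2(5H)-one, via silyl hemiaminal 22 (not isolated), via iminium salt 23 (not isolated)
Conditions: IrCl(CO)(PPh3)2 (1 mol%), (Me2HSi)2O, toluene, rt; then 21, CF3CO2H, CH2Cl2, −78 to 0 °C; aq. NaHCO3
Reagents that add atoms: none
Why: Iridium-catalysed hydrosilylation reduces only the tertiary lactam (lactones are inert), acid ionizes the silyl hemiaminal to the bicyclic iminium ion, and the vinylogous Mannich addition of the silyloxyfuran should occur on the face anti to the azepane carbon C9 (C3 of the bicycle S, trans across ring B) through the usual open synclinal transition state that gives the threo adduct (butenolide C5 S).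

Step 12
Reactants: 24 (5S)-3-methyl-5-[(3S,9R,9aS)-9-{(1S)-1-[(2R,4S)-4-methyl-5-oxooxolan-2-yl]propyl}octahydro-1H-pyrrolo[1,2-a]azepin-3-yl]furan-2(5H)-one
Product: 25 (3S,5S)-3-methyl-5-[(3S,9R,9aS)-9-{(1S)-1-[(2R,4S)-4-methyl-5-oxooxolan-2-yl]propyl}octahydro-1H-pyrrolo[1,2-a]azepin-3-yl]oxolan-2-one
Conditions: H2 (1 atm), Pd/C, EtOAc, rt
Reagents that add atoms: none
Why: Heterogeneous hydrogenation of the butenolide C=C from the face opposite to the bulky C5 substituent should place the new methyl group cis to it (3S) and completes ring C.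

Compound list
1 | (S)-5-(hydroxymethyl)pyrrolidin-2-one | OC[C@@H]1CCC(=O)N1 | starting material
2 | ethyl 2-(triphenyl-λ5-phosphanylidene)butanoate | CCOC(=O)C(CC)=P(c1ccccc1)(c1ccccc1)c1ccccc1 | starting material
3 | (2S)-5-oxopyrrolidine-2-carbaldehyde | O=C[C@@H]1CCC(=O)N1 | intermediate
4 | ethyl (2E)-2-ethyl-3-[(2S)-5-oxopyrrolidin-2-yl]prop-2-enoate | CCOC(=O)/C(CC)=C/[C@@H]1CCC(=O)N1 | intermediate
5 | 1-bromo-4-chlorobutane | ClCCCCBr | starting material
6 | (4-chlorobutyl)magnesium bromide | ClCCCC[Mg]Br | intermediate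
7 | {[(3R)-7-chloro-1-ethoxy-2-ethyl-3-[(2S)-5-oxo-1-(trimethylsilyl)pyrrolidin-2-yl]hept-1-en-1-yl]oxy}trimethylsilane | CCOC(O[Si](C)(C)C)=C(CC)[C@@H](CCCCCl)[C@@H]1CCC(=O)N1[Si](C)(C)C | intermediate
8 | ethyl (2S,3R)-7-chloro-2-ethyl-3-[(2S)-5-oxopyrrolidin-2-yl]heptanoate | CC[C@@H]([C@@H](CCCCCl)[C@@H]1CCC(=O)N1)C(=O)OCC | intermediate
9 | ethyl (2S)-2-[(9R,9aS)-3-oxooctahydro-1H-pyrrolo[1,2-a]azepin-9-yl]butanoate | CC[C@@H]([C@H]1CCCCN2[C@H]1CCC2=O)C(=O)OCC | intermediate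
10 | (2S)-2-[(9R,9aS)-3-oxooctahydro-1H-pyrrolo[1,2-a]azepin-9-yl]butanoic acid | CC[C@@H]([C@H]1CCCCN2[C@H]1CCC2=O)C(=O)O | intermediate
11 | (R)-3-bromo-2-methylpropan-1-ol | OC[C@@H](C)CBr | starting material
12 | (R)-3-iodo-2-methylpropan-1-ol | OC[C@@H](C)CI | intermediate
13 | (2R)-3-iodo-2-methylpropyl (2S)-2-[(9R,9aS)-3-oxooctahydro-1H-pyrrolo[1,2-a]azepin-9-yl]butanoate | CC[C@@H]([C@H]1CCCCN2[C@H]1CCC2=O)C(=O)OC[C@@H](C)CI | intermediate
14 | diiodosamarium (4S)-4-methyl-2-{(1S)-1-[(9R,9aS)-3-oxooctahydro-1H-pyrrolo[1,2-a]azepin-9-yl]propyl}oxolan-2-olate | CC[C@@H]([C@H]1CCCCN2[C@H]1CCC2=O)C1(O[Sm](I)I)C[C@H](C)CO1 | intermediate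
15 | (9R,9aS)-9-[(3S,6S)-7-hydroxy-6-methyl-4-oxoheptan-3-yl]octahydro-3H-pyrrolo[1,2-a]azepin-3-one | CC[C@@H]([C@H]1CCCCN2[C@H]1CCC2=O)C(=O)C[C@H](C)CO | intermediate
16 | (9R,9aS)-9-[(3S,4R,6S)-4,7-dihydroxy-6-methylheptan-3-yl]octahydro-3H-pyrrolo[1,2-a]azepin-3-one | CC[C@@H]([C@H]1CCCCN2[C@H]1CCC2=O)[C@H](O)C[C@H](C)CO | intermediate
17 | (2S,4R,5S)-4-hydroxy-2-methyl-5-[(9R,9aS)-3-oxooctahydro-1H-pyrrolo[1,2-a]azepin-9-yl]heptanal | CC[C@@H]([C@H]1CCCCN2[C@H]1CCC2=O)[C@H](O)C[C@H](C)C=O | intermediate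
18 | (9R,9aS)-9-{(1S)-1-[(2R,4S)-5-hydroxy-4-methyloxolan-2-yl]propyl}octahydro-3H-pyrrolo[1,2-a]azepin-3-one | CC[C@@H]([C@H]1CCCCN2[C@H]1CCC2=O)[C@H]1C[C@H](C)C(O)O1 | intermediate
19 | (9R,9aS)-9-{(1S)-1-[(2R,4S)-4-methyl-5-oxooxolan-2-yl]propyl}octahydro-3H-pyrrolo[1,2-a]azepin-3-one | CC[C@@H]([C@H]1CCCCN2[C@H]1CCC2=O)[C@H]1C[C@H](C)C(=O)O1 | intermediate
20 | 3-methylfuran-2(5H)-one | CC1=CCOC1=O | starting material
21 | triisopropyl[(3-methylfuran-2-yl)oxy]silane | Cc1ccoc1O[Si](C(C)C)(C(C)C)C(C)C | intermediate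
22 | (3S,5R)-3-methyl-5-{(1S)-1-[(9R,9aS)-3-{[dimethyl(dimethylsilyloxy)silyl]oxy}octahydro-1H-pyrrolo[1,2-a]azepin-9-yl]propyl}oxolan-2-one | CC[C@@H]([C@H]1CCCCN2[C@H]1CCC2O[Si](C)(C)O[SiH](C)C)[C@H]1C[C@H](C)C(=O)O1 | intermediate
23 | (9R,9aS)-9-{(1S)-1-[(2R,4S)-4-methyl-5-oxooxolan-2-yl]propyl}-2,5,6,7,8,9-hexahydro-1H-pyrrolo[1,2-a]azepin-4(9aH)-ium trifluoroacetate (N4=C3 iminium) | CC[C@@H]([C@H]1CCCC[N+]2=CCC[C@@H]12)[C@H]1C[C@H](C)C(=O)O1.[O-]C(=O)C(F)(F)F | intermediate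
24 | (5S)-3-methyl-5-[(3S,9R,9aS)-9-{(1S)-1-[(2R,4S)-4-methyl-5-oxooxolan-2-yl]propyl}octahydro-1H-pyrrolo[1,2-a]azepin-3-yl]furan-2(5H)-one | CC[C@@H]([C@H]1CCCCN2[C@H]1CC[C@H]2[C@@H]1C=C(C)C(=O)O1)[C@H]1C[C@H](C)C(=O)O1 | intermediate
25 | (3S,5S)-3-methyl-5-[(3S,9R,9aS)-9-{(1S)-1-[(2R,4S)-4-methyl-5-oxooxolan-2-yl]propyl}octahydro-1H-pyrrolo[1,2-a]azepin-3-yl]oxolan-2-one | CC[C@@H]([C@H]1CCCCN2[C@H]1CC[C@H]2[C@@H]1C[C@H](C)C(=O)O1)[C@H]1C[C@H](C)C(=O)O1 | target

Total step count: 12. Longest linear sequence: 10 steps (steps 1–4, 6–9, 11 and 12, from 1).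

Steps most likely to fail

Step 2. The 1,4-addition to the hindered trisubstituted enoate may be slow, and the protonation that sets the ethyl-bearing centre may show poor facial selectivity. The fallback sets out from 4 and returns at 10. DIBAL-H reduction of 4 should give the allylic alcohol (5S)-5-[(1E)-2-(hydroxymethyl)but-1-en-1-yl]pyrrolidin-2-one F1. Esterification with picolinic acid (DCC, DMAP) gives the picolinate [(2E)-2-ethyl-3-[(2S)-5-oxopyrrolidin-2-yl]prop-2-en-1-yl] pyridine-2-carboxylate F2. Copper-mediated anti-SN2' allylic substitution with Grignard reagent 6 (CuBr·SMe2, THF, −78 °C), again anti to the ring nitrogen, should give the 1,1-disubstituted alkene (5S)-5-[(3R)-7-chloro-2-ethylhept-1-en-3-yl]pyrrolidin-2-one F3. NaH and NaI in DMF close ring A to (9R,9aS)-9-(but-1-en-2-yl)octahydro-3H-pyrrolo[1,2-a]azepin-3-one F4. Hydroboration with 9-BBN anti to the larger allylic substituent, then NaBO3, should set the ethyl-bearing centre in the alcohol (9R,9aS)-9-[(2S)-1-hydroxybutan-2-yl]octahydro-3H-pyrrolo[1,2-a]azepin-3-one F5, and TEMPO/PhI(OAc)2 in aqueous MeCN oxidizes F5 to acid 10.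

Step 11. The furan may attack the iminium carbon with poor facial selectivity, and threo selectivity at the butenolide carbon may be lost. The fallback sets out from 19 and returns at 25, building ring C stepwise. The silyl hemiaminal 22, made as in step 11, is treated with vinylmagnesium bromide at −78 °C (reductive vinylation, small nucleophile anti to C9) to give (3S,5R)-3-methyl-5-{(1S)-1-[(3S,9R,9aS)-3-ethenyloctahydro-1H-pyrrolo[1,2-a]azepin-9-yl]propyl}oxolan-2-one F10. Ozonolysis of its trifluoroacetate salt (O3, then Me2S) gives the amino aldehyde (3S,9R,9aS)-9-{(1S)-1-[(2R,4S)-4-methyl-5-oxooxolan-2-yl]propyl}octahydro-1H-pyrrolo[1,2-a]azepine-3-carbaldehyde F11, used at once. Zinc-mediated Barbier allylation with ethyl 2-(bromomethyl)acrylate under chelation control (new hydroxyl syn to nitrogen) gives the hydroxy ester ethyl 2-{(2S)-2-hydroxy-2-[(3S,9R,9aS)-9-{(1S)-1-[(2R,4S)-4-methyl-5-oxooxolan-2-yl]propyl}octahydro-1H-pyrrolo[1,2-a]azepin-3-yl]ethyl}prop-2-enoate F12. Acid closes it to the α-methylene lactone (5S)-3-methylidene-5-[(3S,9R,9aS)-9-{(1S)-1-[(2R,4S)-4-methyl-5-oxooxolan-2-yl]propyl}octahydro-1H-pyrrolo[1,2-a]azepin-3-yl]oxolan-2-one F13, and hydrogenation (H2, Pd/C) from the face opposite to the ring substituent gives 25.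

Step 7. The alkylsamarium may be protonated or lose iodide reductively before it attacks the hindered ester carbonyl. The fallback sets out from 10 and returns at 15, with an intermolecular acylation in place of the ring closure. Thioesterification of 10 (EtSH, EDC, DMAP) gives S-ethyl (2S)-2-[(9R,9aS)-3-oxooctahydro-1H-pyrrolo[1,2-a]azepin-9-yl]butanethioate F6. Alcohol 12 is silylated (t-BuMe2SiCl, imidazole) to tert-butyl{[(2R)-3-iodo-2-methylpropyl]oxy}dimethylsilane F7 and converted with zinc dust into [(2R)-3-{[tert-butyl(dimethyl)silyl]oxy}-2-methylpropyl]zinc iodide F8. Fukuyama coupling of F6 with F8 (PdCl2(PPh3)2, toluene) gives the ketone (9R,9aS)-9-[(3S,6S)-7-{[tert-butyl(dimethyl)silyl]oxy}-6-methyl-4-oxoheptan-3-yl]octahydro-3H-pyrrolo[1,2-a]azepin-3-one F9, and Bu4NF removes the silyl group to give 15.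

Further compounds
F1 | step 2 | (5S)-5-[(1E)-2-(hydroxymethyl)but-1-en-1-yl]pyrrolidin-2-one | OC/C(CC)=C/[C@@H]1CCC(=O)N1
F2 | step 2 | [(2E)-2-ethyl-3-[(2S)-5-oxopyrrolidin-2-yl]prop-2-en-1-yl] pyridine-2-carboxylate | O=C(OC/C(CC)=C/[C@@H]1CCC(=O)N1)c1ccccn1
F3 | step 2 | (5S)-5-[(3R)-7-chloro-2-ethylhept-1-en-3-yl]pyrrolidin-2-one | C=C(CC)[C@@H](CCCCCl)[C@@H]1CCC(=O)N1
F4 | step 2 | (9R,9aS)-9-(but-1-en-2-yl)octahydro-3H-pyrrolo[1,2-a]azepin-3-one | C=C(CC)[C@H]1CCCCN2[C@H]1CCC2=O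
F5 | step 2 | (9R,9aS)-9-[(2S)-1-hydroxybutan-2-yl]octahydro-3H-pyrrolo[1,2-a]azepin-3-one | CC[C@@H]([C@H]1CCCCN2[C@H]1CCC2=O)CO
F6 | step 7 | S-ethyl (2S)-2-[(9R,9aS)-3-oxooctahydro-1H-pyrrolo[1,2-a]azepin-9-yl]butanethioate | CC[C@@H]([C@H]1CCCCN2[C@H]1CCC2=O)C(=O)SCC
F7 | step 7 | tert-butyl{[(2R)-3-iodo-2-methylpropyl]oxy}dimethylsilane | CC(C)(C)[Si](C)(C)OC[C@@H](C)CI
F8 | step 7 | [(2R)-3-{[tert-butyl(dimethyl)silyl]oxy}-2-methylpropyl]zinc iodide | CC(C)(C)[Si](C)(C)OC[C@@H](C)C[Zn]I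
F9 | step 7 | (9R,9aS)-9-[(3S,6S)-7-{[tert-butyl(dimethyl)silyl]oxy}-6-methyl-4-oxoheptan-3-yl]octahydro-3H-pyrrolo[1,2-a]azepin-3-one | CC[C@@H]([C@H]1CCCCN2[C@H]1CCC2=O)C(=O)C[C@H](C)CO[Si](C)(C)C(C)(C)C
F10 | step 11 | (3S,5R)-3-methyl-5-{(1S)-1-[(3S,9R,9aS)-3-ethenyloctahydro-1H-pyrrolo[1,2-a]azepin-9-yl]propyl}oxolan-2-one | CC[C@@H]([C@H]1CCCCN2[C@H]1CC[C@H]2C=C)[C@H]1C[C@H](C)C(=O)O1
F11 | step 11 | (3S,9R,9aS)-9-{(1S)-1-[(2R,4S)-4-methyl-5-oxooxolan-2-yl]propyl}octahydro-1H-pyrrolo[1,2-a]azepine-3-carbaldehyde | CC[C@@H]([C@H]1CCCCN2[C@H]1CC[C@H]2C=O)[C@H]1C[C@H](C)C(=O)O1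
F12 | step 11 | ethyl 2-{(2S)-2-hydroxy-2-[(3S,9R,9aS)-9-{(1S)-1-[(2R,4S)-4-methyl-5-oxooxolan-2-yl]propyl}octahydro-1H-pyrrolo[1,2-a]azepin-3-yl]ethyl}prop-2-enoate | CC[C@@H]([C@H]1CCCCN2[C@H]1CC[C@H]2[C@@H](O)CC(=C)C(=O)OCC)[C@H]1C[C@H](C)C(=O)O1
F13 | step 11 | (5S)-3-methylidene-5-[(3S,9R,9aS)-9-{(1S)-1-[(2R,4S)-4-methyl-5-oxooxolan-2-yl]propyl}octahydro-1H-pyrrolo[1,2-a]azepin-3-yl]oxolan-2-one | CC[C@@H]([C@H]1CCCCN2[C@H]1CC[C@H]2[C@@H]1CC(=C)C(=O)O1)[C@H]1C[C@H](C)C(=O)O1
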